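# Larreantin by photochemical Wolff rearrangement and aryl ketene–methoxyacetylene benzannulation

Compound numbers are those of the steps and of the compound list. Positions on the bicyclic core are always given in the numbering of the target quinone (C1 carbonyl peri to C8), also for the naphthol and for the open-chain intermediates of the key step.

## Analysis of the target

Larreantin (24) is a 1,4-naphthoquinone. Ring A (C1–C4, C4a, C8a) is the quinone ring, with a methoxy group on C2 and hydrogen on C3. Ring B (C4a, C5–C8, C8a) is benzenoid and carries hydrogen on C5, a 4-hydroxy-3-methoxybenzyl group on C6, a methyl group on C7 and a 4-hydroxy-3-methoxyphenyl group on C8. There is no stereocentre, and because the C8 aryl ring has no ortho substituent, the biaryl axis between the C7 methyl group and the peri C1 carbonyl is not a stereogenic element that needs control. The sensitive parts are the 2-methoxyquinone and the two free guaiacol units. The former is a vinylogous ester that loses or exchanges its methoxy group with nucleophiles and base and is a Michael acceptor at C3; the latter are oxidised more easily than ordinary phenols. The synthesis is hard for two reasons. Ring B has three different carbon substituents on the adjacent carbons C6, C7 and C8, the last one peri to C1. The methoxy group must also sit next to the carbonyl that is peri to the aryl group (C1) and not next to C4, although the two carbonyls differ very little. The plan rests on reading the C2(OMe)–C3(H) unit as a two-carbon alkyne and C4 and C1 as the carbonyl and diazo carbons of an aryl diazomethyl ketone. Ring B then arrives whole as a benzoic acid with only one free ortho carbon (C4a).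

## Retrosynthetic reasoning

Target 24 is traced back to its bis(benzyl ether) 22 by turning the two phenolic O–H bonds into O–CH2Ph bonds. The guaiacol hydroxyl groups cannot be free when ring A is oxidised to the quinone, nor in the organometallic steps. Benzyl ethers last through all of these and fall to hydrogenolysis. Under hydrogen the quinone only goes to hydroquinone 23, which returns to 24 on aerobic work-up, so deprotection can be the last step.

In 22 the C1=O bond is cut, which leaves naphthol 21 with the hydroxyl group on C4, the methoxy group on C2 and hydrogen on C1 and C3. C1 is para to the hydroxyl group, so a phenol-to-para-quinone oxidation restores the quinone. The forward step must oxygenate C1 and not the ortho carbon C3. Nothing else in ring A changes, because the methoxy group already sits on the carbon next to C1.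

Ring A of 21 is then taken apart completely, at C1–C2, C3–C4 and C4–C4a, and the C8a–C1 bond is traced to a 1,2-aryl shift. These are all the bonds of ring A that do not belong to ring B. Ring B therefore emerges untouched as the aryl group of diazomethyl ketone 14, and C2–C3 emerges as methoxyacetylene 17. The cut is made here and not in ring B because ring B has three different carbon substituents in a row, which are easier to place on a monocyclic benzene by cross-coupling than to build by annulation. Ring A has one substituent, whose position follows from the polarity of 17. The forward reaction must convert 14 into aryl ketene 18 by a Wolff shift, add 17 in the right orientation to give cyclobutenone 19, and carry 19 through dienylketene 20 to the naphthol by electrocyclic opening and closure. The closure can only go to C4a, since the other ortho carbon (C8) is substituted.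

Diazoketone 14 is cut between the carbonyl carbon (C4) and the diazo carbon (C1), which is the acylation of a diazoalkane by acid chloride 13, made from benzoic acid 12. The whole substitution problem of ring B is thereby moved into a benzoic acid with the aryl group ortho, the methyl group meta and the benzyl group para to the carboxyl group.

In 12 the bond between C8 and the guaiacyl ring is cut (Suzuki–Miyaura coupling of bromo acid 10 with boronic acid 11). This bond is made last among the ring B bonds for two reasons. Its bromide is the most hindered halide and is best kept as the unreactive site while the other positions are dealt with. The electron-rich aryl ring is also still absent when the amino group is diazotised, so intramolecular azo coupling onto it cannot occur.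

Acid 10 is cut at the bond between the carboxyl carbon and C8a, back to iodide 8 (iodine–magnesium exchange through 9, then carboxylation). The C–I bond of 8 is traced to the C–N bond of aniline 6 through diazonium salt 7. The amino group is thus used twice, first as the para director that defines C6 and then as the handle that becomes the carboxyl carbon. Iodine is chosen at this carbon so that the exchange distinguishes it cleanly from the C8 bromine.

In 6 the C6–CH2 bond is cut (Negishi coupling of aryl iodide 2 with benzylzinc chloride 5). The bond is made at the iodide in the presence of the bromide, which is possible because of the intrinsic difference between C–I and C–Br and the double ortho substitution of the bromide. Reagent 5 goes back to chloride 4 and alcohol 3.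

Iodide 2 goes back to aniline 1 by cutting the C–I bond, the iodine entering para to nitrogen. In 1 the nitrogen, the bromine and the methyl group already sit on three adjacent carbons in the order needed for C8a, C8 and C7.

Methoxyacetylene 17 goes back to acetal 15 by two eliminations through acetylide 16.

## Alternatives that were turned down

Alternative 1: Ring B is disconnected at C6–C7 and C8–C8a by an intramolecular dehydrogenative Diels–Alder reaction.
- Forward key step: propargyl cinnamate A1 would be heated in nitrobenzene. The styrene part (ortho carbon, ipso carbon and the two alkene carbons) serves as diene and the arylalkyne as dienophile, and the first cycloadduct gives up H2 to the solvent. The product is arylnaphthalene lactone A2, with ring A as a 1,2,4-trimethoxybenzene and a γ-lactone across C6 and C7 (carbonyl on C6).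
- For it: the route is convergent from two simple halves, the tether fixes the regiochemistry, and the only free ortho carbon of the trimethoxyphenyl ring becomes C8a. The 1,4-dimethoxy pattern later gives the 2-methoxy-1,4-quinone by oxidative demethylation with no choice of site. On that point it is stronger than the chosen route, whose naphthol oxidation must select C1 over C3.
- Against it: C6 and C7 emerge at the wrong oxidation level and without the second aryl group. The lactone carbonyl must be turned into ArCH2 by mono-addition of an aryl nucleophile (which tends to over-add) and reduction of two C–O bonds, and the CH2O carbon must be reduced to CH3. With oxidative demethylation and MOM removal this is at least four steps after A2.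
- Against it, mechanistically: the ester tether prefers the conformation in which the reacting ends point apart, and the alkyne is not activated because the carbonyl sits on the diene side. High temperature is therefore needed, at which partial dehydrogenation and loss of MOM groups become likely. The final oxidation with (NH4)2Ce(NO3)6 would also have to spare two dialkoxyarene rings and a diarylmethane.
- Comparison: the chosen route places benzyl, methyl and aryl on ring B by cross-coupling at defined halogen positions, needs no oxidation-level correction, and has two steps after ring formation. In place of the unambiguous quinone formation it offers a mild final oxidation that leaves the guaiacyl rings alone.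

Alternative 2: Ring B is disconnected at C8–C8a and C4a–C5 by an intermolecular Diels–Alder reaction.
- Forward key step: diene A3 would add across the brominated double bond of bromomethoxyquinone A4 and HBr would be lost in the same pot. The product is 5,8-dihydronaphthoquinone A5 with the complete carbon skeleton (racemic at C8, which is irrelevant). Tautomerisation to the hydroquinone, oxidation and desilylation would follow.
- For it: this is the shortest plan. The whole skeleton forms in one convergent step that mirrors a plausible biogenesis from a lignan-type diene and a methoxyquinone, and only aromatisation and deprotection follow. On step economy and convergence it is clearly stronger than the chosen route.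
- For it, regiochemistry: the prediction is favourable. In A4 the methoxy group deactivates the carbonyl that becomes C4, so the future C1 carbonyl and the bromine both direct the nucleophilic diene terminus to the CH carbon (future C4a). The CH2 terminus of A3 is its more nucleophilic and less hindered end.
- Against it: the prediction rests on a balance of orbital coefficients in a diene whose 2-methyl group opposes its 1-aryl and 3-benzyl groups. The C8–C8a bond must join an aryl-bearing carbon to a fully substituted, bromine-bearing carbon. A3 contains a CH2 group that is both allylic and benzylic and can slip into conjugation to give the isomeric 1,4-diaryl diene, which would lead to a different adduct. A3 also needs its own stereodefined synthesis, and an electron-rich styryl diene with a bromoquinone invites electron transfer and polymerisation. A wrong regioisomer would differ from A5 only in which carbonyl is next to the methoxy group and could not be corrected.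
- Comparison: the chosen route is about twice as long. In exchange, every regiochemical element follows from connectivity: the ring B pattern from the halogen pattern of 2, the methoxy/aryl relationship from the polarity of 17 and the single free ortho carbon.

Alternative 3: Ring B is disconnected at C6–C7 and C7–C8 by a one-carbon ring expansion.
- Forward key step: dibromocarbene (CHBr3, KOt-Bu) would add to the tetrasubstituted double bond of indene A6 (the future C6 and C8). The dibromocyclopropane opens with loss of bromide and of a proton from C5 to give 7-bromonaphthalene A7. The bromine must then be exchanged for methyl, ring A oxidised with (NH4)2Ce(NO3)6 and the MOM groups removed.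
- For it: the inserted carbon lands exactly between the benzyl-bearing and the aryl-bearing carbon. A6 is accessible by classical carbonyl chemistry, the bromine at C7 would allow other alkyl groups, and the quinone again follows from a 1,4-dimethoxy pattern without an ortho/para question. On that last point it is stronger than the chosen route.
- Against it: the C5 methylene of A6 is acidic under KOt-Bu. The double bond can migrate, or the indenyl anion can react with the carbene at either terminus, so the carbon may be inserted between C5 and C6 to give the regioisomer with bromine and benzyl exchanged. The alkene is tetrasubstituted and the carbene is electrophilic toward the trimethoxyarene as well. Replacing a bromine flanked by benzyl and aryl with methyl is a hindered coupling, and the cerium oxidation has the same chemoselectivity problem as in alternative 1. Three steps follow the key step.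
- Comparison: the chosen route brings the C7 methyl group in from the start, has no base-labile regiochemistry in the ring-forming step, and ends with two mild steps.

Key step: step 10

Remark on the chemistry: the guaiacol hydroxyl groups are carried as benzyl ethers from the O-benzyl building blocks 3 and 11, which are assumed to be purchasable. Diazomethane and methoxyacetylene are handled as cold dilute solutions behind a shield.

## Route

Step 1
Reactants: 1 2-bromo-3-methylaniline
Product: 2 2-bromo-4-iodo-3-methylaniline
Conditions: NIS (1.0 equiv), MeCN, 0 → 20 °C, dark
Reagents that add atoms: N-iodosuccinimide, O=C1CCC(=O)N1I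
Why: Electrophilic aromatic iodination; the amino group is the strongest director and sends the iodine to its para carbon, which is also ortho to the methyl group, while the ortho carbon C6 is the minor site and one equivalent of reagent limits di-iodination.

Step 2
Reactants: 3 4-(benzyloxy)-3-methoxybenzyl alcohol
Product: 4 4-(benzyloxy)-3-methoxybenzyl chloride
Conditions: SOCl2 (1.2 equiv), CH2Cl2, 0 → 20 °C; used crude
Reagents that add atoms: thionyl chloride, O=S(Cl)Cl
Why: Chlorodehydroxylation of an electron-rich benzylic alcohol through its chlorosulfite; the aryl benzyl and aryl methyl ethers are inert, and the solvolysis-prone chloride is used without purification.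

Step 3
Reactants: 4 4-(benzyloxy)-3-methoxybenzyl chloride
Product: 5 [4-(benzyloxy)-3-methoxybenzyl]zinc chloride (THF solution, titrated and used as such)
Conditions: Zn dust (1.5 equiv, activated with BrCH2CH2Br and Me3SiCl), LiCl (1.5 equiv), THF, 25 °C
Reagents that add atoms: zinc, [Zn]
Why: Direct oxidative insertion of LiCl-activated zinc into the benzylic C–Cl bond; LiCl keeps the organozinc in solution and the mild conditions keep Wurtz homocoupling low.

Step 4
Reactants: 2 2-bromo-4-iodo-3-methylaniline; 5 [4-(benzyloxy)-3-methoxybenzyl]zinc chloride (1.2 equiv)
Product: 6 4-[4-(benzyloxy)-3-methoxybenzyl]-2-bromo-3-methylaniline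
Conditions: Pd(PPh3)4 (3 mol %), THF, 25 → 40 °C
Reagents that add atoms: none
Why: Negishi sp2–sp3 cross-coupling; zerovalent palladium inserts into the C–I bond far faster than into the C–Br bond, which is additionally flanked by NH2 and CH3, and a benzylzinc halide is not basic enough to be quenched by the aniline N–H.

Step 5
Reactants: 6 4-[4-(benzyloxy)-3-methoxybenzyl]-2-bromo-3-methylaniline
Product: 8 1-[4-(benzyloxy)-3-methoxybenzyl]-3-bromo-4-iodo-2-methylbenzene, via arenediazonium tosylate 7 (not isolated)
Conditions: p-TsOH·H2O (3 equiv), NaNO2 (2 equiv), KI (2.5 equiv), MeCN/H2O, 10 → 20 °C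
Reagents that add atoms: potassium iodide, [K+].[I-]
Why: Sandmeyer-type iododediazoniation, in which iodide reduces the diazonium ion without copper and MeCN keeps the lipophilic substrate dissolved; the step is placed before the biaryl coupling so that no electron-rich aryl ring sits ortho to the diazonium group.

Step 6
Reactants: 8 1-[4-(benzyloxy)-3-methoxybenzyl]-3-bromo-4-iodo-2-methylbenzene
Product: 10 4-[4-(benzyloxy)-3-methoxybenzyl]-2-bromo-3-methylbenzoic acid, via 2-bromoarylmagnesium chloride 9 (not isolated)
Conditions: i-PrMgCl·LiCl (1.1 equiv), THF, −40 °C; CO2 (g), −40 → 20 °C; 1 M HCl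
Reagents that add atoms: carbon dioxide, O=C=O
Why: Iodine–magnesium exchange is selective for C–I over C–Br, the ortho-bromoarylmagnesium species does not eliminate to the aryne at −40 °C, and carboxylation of the Grignard reagent gives the benzoic acid.

Step 7
Reactants: 10 4-[4-(benzyloxy)-3-methoxybenzyl]-2-bromo-3-methylbenzoic acid; 11 [4-(benzyloxy)-3-methoxyphenyl]boronic acid (1.5 equiv)
Product: 12 4-[4-(benzyloxy)-3-methoxybenzyl]-2-[4-(benzyloxy)-3-methoxyphenyl]-3-methylbenzoic acid
Conditions: Pd(OAc)2 (3 mol %), SPhos (6 mol %), K3PO4 (4 equiv), toluene/H2O, 90 °C; then 1 M HCl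
Reagents that add atoms: none
Why: Suzuki–Miyaura coupling of a di-ortho-substituted aryl bromide; the bulky electron-rich biarylphosphine makes oxidative addition and reductive elimination at the hindered carbon feasible, the boronic acid has no ortho substituent, and the carboxylate is tolerated in the aqueous basic medium.

Step 8
Reactants: 12 4-[4-(benzyloxy)-3-methoxybenzyl]-2-[4-(benzyloxy)-3-methoxyphenyl]-3-methylbenzoic acid
Product: 14 1-{4-[4-(benzyloxy)-3-methoxybenzyl]-2-[4-(benzyloxy)-3-methoxyphenyl]-3-methylphenyl}-2-diazoethan-1-one, via acid chloride 13 (not isolated)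
Conditions: (COCl)2 (1.3 equiv), DMF (cat.), CH2Cl2, 0 °C; evaporate cold; CH2N2 (3 equiv), Et2O/THF, 0 → 20 °C
Reagents that add atoms: diazomethane, C=[N+]=[N-]
Why: First stage of the Arndt–Eistert sequence, in which the acid chloride acylates diazomethane and a second equivalent takes up the HCl; the acid chloride is made cold without Lewis acid and used at once so that it does not acylate the neighbouring electron-rich ring.

Step 9
Reactants: 15 chloroacetaldehyde dimethyl acetal
Product: 17 methoxyacetylene, via sodium methoxyethynide 16 (not isolated)
Conditions: NaNH2 (3.1 equiv), liquid NH3, −33 °C; evaporate NH3; cold brine, −70 °C; distil the low-boiling alkyne into cold ClCH2CH2Cl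
Reagents that add atoms: none
Why: Two successive base-induced β-eliminations (methanol to the 2-chlorovinyl ether, then HCl), with the third equivalent of NaNH2 holding the product as its acetylide until the aqueous quench; this is the standard preparation of 1-alkoxyalkynes from chloroacetaldehyde acetals.

Step 10
Reactants: 14 1-{4-[4-(benzyloxy)-3-methoxybenzyl]-2-[4-(benzyloxy)-3-methoxyphenyl]-3-methylphenyl}-2-diazoethan-1-one; 17 methoxyacetylene (4 equiv)
Product: 21 7-[4-(benzyloxy)-3-methoxybenzyl]-5-[4-(benzyloxy)-3-methoxyphenyl]-3-methoxy-6-methylnaphthalen-1-ol, via aryl ketene 18 (not isolated), via 4-aryl-3-methoxycyclobutenone 19 (not isolated), via dienylketene 20 (not isolated)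
Conditions: ClCH2CH2Cl (0.02 M), Ar, hν (medium-pressure Hg lamp, Pyrex filter, λ > 300 nm), 10–20 °C, closed vessel; then 80 °C
Reagents that add atoms: none
Why: Light above 300 nm is absorbed by the diazoketone but not by the benzyl guaiacyl ethers, and loss of N2 with 1,2-shift of the aryl group (Wolff rearrangement, new bond C8a–C1) gives aryl ketene 18. Ynol ether 17 adds to the C=C bond of 18 in a polar [2+2] cycloaddition in which its nucleophilic CH carbon bonds to the electrophilic ketene carbonyl carbon (C3–C4) and its oxygen-bearing carbon to the aryl-bearing carbon (C1–C2), so that cyclobutenone 19 carries the methoxy group on C2. At 80 °C 19 opens by reversible conrotatory 4π electrocyclic cleavage of the C1–C4 bond to dienylketene 20, and only the isomer with the aryl group cis to the ketene arm can react further, which drains the equilibrium. Ring A then closes by a thermal disrotatory 6π electrocyclisation in which the ketene carbon C4 bonds to C4a, the C4a=C8a bond of ring B serving as the third π bond, and a proton shift from C4a to oxygen restores aromaticity to give naphthol 21. The closest known reaction type is the photochemical Wolff variant of the Danheiser benzannulation of aryl diazomethyl ketones with alkoxyalkynes, whose thermal relative is the Smith–Hoehn naphthol synthesis from aryl ketenes and alkynes. Two selectivities are needed: the orientation of the [2+2] step, secured by the matched polarity of ketene and ynol ether, and the site of ring closure, secured by the substrate because C8 already bears the aryl group and C4a is the only free ortho carbon. No stereocentre remains in 21, since the one at C1 of 19 is erased on ring opening. Excess 17 and high dilution favour the cross-cycloaddition over dimerisation of 18.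

Step 11
Reactants: 21 7-[4-(benzyloxy)-3-methoxybenzyl]-5-[4-(benzyloxy)-3-methoxyphenyl]-3-methoxy-6-methylnaphthalen-1-ol
Product: 22 6-[4-(benzyloxy)-3-methoxybenzyl]-8-[4-(benzyloxy)-3-methoxyphenyl]-2-methoxy-7-methylnaphthalene-1,4-dione
Conditions: (KSO3)2NO (2.5 equiv), aq. KH2PO4 (pH 6), acetone/H2O, 0 → 20 °C
Reagents that add atoms: potassium nitrosodisulfonate, [K+].[K+].[O-]S(=O)(=O)N([O])S(=O)(=O)[O-]
Why: Teuber oxidation, in which one (KSO3)2NO radical removes the phenolic hydrogen, a second couples at C1 para to the oxygen, and loss of HN(SO3K)2 gives the para-quinone; attack at C1 and not C3 should be favoured because only the C1 adduct has the C2 methoxy group conjugated with the C4 carbonyl as a vinylogous ester, and benzyl ethers and the diarylmethane are inert to this one-electron oxidant.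

Step 12
Reactants: 22 6-[4-(benzyloxy)-3-methoxybenzyl]-8-[4-(benzyloxy)-3-methoxyphenyl]-2-methoxy-7-methylnaphthalene-1,4-dione
Product: 24 larreantin, via hydroquinone 23 (not isolated)
Conditions: H2 (1 atm), 10% Pd/C, EtOAc/MeOH, 20 °C; filter; stir under air, 20 °C
Reagents that add atoms: none
Why: Hydrogenolysis of the two benzyl aryl ethers; under H2 the quinone is reduced only to hydroquinone 23, which air should re-oxidise once the catalyst is filtered off, and the diarylmethane C–C bond and the methyl ethers are not cleaved.

## Compound list

1 | 2-bromo-3-methylaniline | Cc1cccc(N)c1Br | starting material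
2 | 2-bromo-4-iodo-3-methylaniline | Cc1c(I)ccc(N)c1Br | intermediate
3 | 4-(benzyloxy)-3-methoxybenzyl alcohol | COc1cc(CO)ccc1OCc1ccccc1 | starting material
4 | 4-(benzyloxy)-3-methoxybenzyl chloride | COc1cc(CCl)ccc1OCc1ccccc1 | intermediate
5 | [4-(benzyloxy)-3-methoxybenzyl]zinc chloride | COc1cc(C[Zn]Cl)ccc1OCc1ccccc1 | intermediate
6 | 4-[4-(benzyloxy)-3-methoxybenzyl]-2-bromo-3-methylaniline | Cc1c(Cc2ccc(OCc3ccccc3)c(OC)c2)ccc(N)c1Br | intermediate
7 | 4-[4-(benzyloxy)-3-methoxybenzyl]-2-bromo-3-methylbenzenediazonium p-toluenesulfonate | Cc1c(Cc2ccc(OCc3ccccc3)c(OC)c2)ccc([N+]#N)c1Br.Cc1ccc(S(=O)(=O)[O-])cc1 | intermediate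
8 | 1-[4-(benzyloxy)-3-methoxybenzyl]-3-bromo-4-iodo-2-methylbenzene | Cc1c(Cc2ccc(OCc3ccccc3)c(OC)c2)ccc(I)c1Br | intermediate
9 | {4-[4-(benzyloxy)-3-methoxybenzyl]-2-bromo-3-methylphenyl}magnesium chloride | Cc1c(Cc2ccc(OCc3ccccc3)c(OC)c2)ccc([Mg]Cl)c1Br | intermediate
10 | 4-[4-(benzyloxy)-3-methoxybenzyl]-2-bromo-3-methylbenzoic acid | Cc1c(Cc2ccc(OCc3ccccc3)c(OC)c2)ccc(C(=O)O)c1Br | intermediate
11 | [4-(benzyloxy)-3-methoxyphenyl]boronic acid | COc1cc(B(O)O)ccc1OCc1ccccc1 | starting material
12 | 4-[4-(benzyloxy)-3-methoxybenzyl]-2-[4-(benzyloxy)-3-methoxyphenyl]-3-methylbenzoic acid | Cc1c(Cc2ccc(OCc3ccccc3)c(OC)c2)ccc(C(=O)O)c1-c1ccc(OCc2ccccc2)c(OC)c1 | intermediate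
13 | 4-[4-(benzyloxy)-3-methoxybenzyl]-2-[4-(benzyloxy)-3-methoxyphenyl]-3-methylbenzoyl chloride | Cc1c(Cc2ccc(OCc3ccccc3)c(OC)c2)ccc(C(=O)Cl)c1-c1ccc(OCc2ccccc2)c(OC)c1 | intermediate
14 | 1-{4-[4-(benzyloxy)-3-methoxybenzyl]-2-[4-(benzyloxy)-3-methoxyphenyl]-3-methylphenyl}-2-diazoethan-1-one | [N-]=[N+]=CC(=O)c1ccc(Cc2ccc(OCc3ccccc3)c(OC)c2)c(C)c1-c1ccc(OCc2ccccc2)c(OC)c1 | intermediate
15 | chloroacetaldehyde dimethyl acetal (2-chloro-1,1-dimethoxyethane) | COC(CCl)OC | starting material
16 | sodium methoxyethynide | [Na+].[C-]#COC | intermediate
17 | methoxyacetylene (methoxyethyne) | C#COC | intermediate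
18 | 2-{4-[4-(benzyloxy)-3-methoxybenzyl]-2-[4-(benzyloxy)-3-methoxyphenyl]-3-methylphenyl}ethen-1-one (aryl ketene) | O=C=Cc1ccc(Cc2ccc(OCc3ccccc3)c(OC)c2)c(C)c1-c1ccc(OCc2ccccc2)c(OC)c1 | intermediate
19 | 4-{4-[4-(benzyloxy)-3-methoxybenzyl]-2-[4-(benzyloxy)-3-methoxyphenyl]-3-methylphenyl}-3-methoxycyclobut-2-en-1-one (racemic) | COC1=CC(=O)C1c1ccc(Cc2ccc(OCc3ccccc3)c(OC)c2)c(C)c1-c1ccc(OCc2ccccc2)c(OC)c1 | intermediate
20 | (3E)-4-{4-[4-(benzyloxy)-3-methoxybenzyl]-2-[4-(benzyloxy)-3-methoxyphenyl]-3-methylphenyl}-3-methoxybuta-1,3-dien-1-one (aryl cis to the ketene arm) | O=C=C/C(OC)=C\c1ccc(Cc2ccc(OCc3ccccc3)c(OC)c2)c(C)c1-c1ccc(OCc2ccccc2)c(OC)c1 | intermediate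
21 | 7-[4-(benzyloxy)-3-methoxybenzyl]-5-[4-(benzyloxy)-3-methoxyphenyl]-3-methoxy-6-methylnaphthalen-1-ol | COc1cc(O)c2cc(Cc3ccc(OCc4ccccc4)c(OC)c3)c(C)c(-c3ccc(OCc4ccccc4)c(OC)c3)c2c1 | intermediate
22 | 6-[4-(benzyloxy)-3-methoxybenzyl]-8-[4-(benzyloxy)-3-methoxyphenyl]-2-methoxy-7-methylnaphthalene-1,4-dione | COC1=CC(=O)c2cc(Cc3ccc(OCc4ccccc4)c(OC)c3)c(C)c(-c3ccc(OCc4ccccc4)c(OC)c3)c2C1=O | intermediate
23 | 6-(4-hydroxy-3-methoxybenzyl)-8-(4-hydroxy-3-methoxyphenyl)-2-methoxy-7-methylnaphthalene-1,4-diol | COc1cc(O)c2cc(Cc3ccc(O)c(OC)c3)c(C)c(-c3ccc(O)c(OC)c3)c2c1O | intermediate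
24 | larreantin, 6-(4-hydroxy-3-methoxybenzyl)-8-(4-hydroxy-3-methoxyphenyl)-2-methoxy-7-methylnaphthalene-1,4-dione | COC1=CC(=O)c2cc(Cc3ccc(O)c(OC)c3)c(C)c(-c3ccc(O)c(OC)c3)c2C1=O | target

## Step count and least certain steps

Total: 12 steps. Longest linear sequence: 10 steps (steps 2, 3, 4, 5, 6, 7, 8, 10, 11, 12, from alcohol 3); from aniline 1 it is 9 steps.

Step 10 (key step). Three processes are most likely to go wrong:
- The monosubstituted aryl ketene may dimerise, or be captured by the product naphthol through O-acylation, faster than it adds to the volatile alkyne.
- The 6π closure may be incomplete, because closing onto an arene costs aromatic stabilisation in the transition state.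
- The benzyl aryl ethers may be cleaved photochemically if short-wavelength light reaches them.

The fallback generates the ketene thermally in the dark. It sets out from 14. Wolff rearrangement with AgO2CPh (cat.) and Et3N in aqueous 1,4-dioxane gives arylacetic acid F1, and (COCl)2 converts it into arylacetyl chloride F2. Slow addition of Et3N to F2 and excess 17 in toluene releases ketene 18 at low stationary concentration. The route is rejoined at cyclobutenone 19, which is heated at 110 °C to 21.

Step 11. Oxygenation at the ortho carbon C3 instead of C1 is the main danger. C1 is shielded by the peri aryl group and the neighbouring methoxy group, and 1-naphthols have an inherent tendency toward ortho-quinone formation with this radical oxidant. Over-oxidation is a lesser concern. The fallback is a two-electron, ionic oxidation with a small nucleophile, setting out from 21. PhI(OAc)2 (2.2 equiv) in MeOH at 0 °C should add methanol twice at the para carbon and give quinone monoketal F3. Dilute aqueous acid (AcOH/H2O/THF) then hydrolyses the ketal, and the route is rejoined at 22.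

Step 8. The acid chloride may undergo intramolecular Friedel–Crafts acylation onto the methoxy-activated position of the neighbouring ring. Acylation of diazomethane at the hindered carbonyl may also be slow. The fallback avoids the acid chloride and sets out from 12. MeLi (excess, THF, 0 °C; Me3SiCl quench, then aqueous acid) gives methyl ketone F4. LiN(SiMe3)2 and CF3CO2CH2CF3 at −78 °C give trifluoroacetyl ketone F5. CH3SO2N3, Et3N and H2O in MeCN transfer the diazo group with loss of the trifluoroacetyl group (detrifluoroacetylative diazo transfer), and the route is rejoined at 14.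

Step 7. Oxidative addition at the bromide between carboxylate and methyl may be slow, so that protodeboronation of the electron-rich boronic acid and protodebromination compete. The fallback takes the carboxylate out of the coupling and sets out from 10. MeI and K2CO3 in DMF give methyl ester F6. Coupling with 11 under anhydrous conditions (Pd(OAc)2, SPhos, K3PO4, toluene, 100 °C) gives biaryl ester F7. LiOH in THF/MeOH/H2O at 60 °C saponifies it, and the route is rejoined at 12.

Step 12. The hydroquinone ring may be reduced further on the catalyst, or re-oxidation may be incomplete and accompanied by oxidative coupling of the freed guaiacols. The fallback avoids any reduction: from 22, BCl3 with pentamethylbenzene as benzyl-cation scavenger in CH2Cl2 at −78 °C should cleave the benzyl ethers and leave the quinone untouched. It leads directly to 24 and makes no new compound (F0).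

## Further compounds

F1 | step 10 | {4-[4-(benzyloxy)-3-methoxybenzyl]-2-[4-(benzyloxy)-3-methoxyphenyl]-3-methylphenyl}acetic acid | OC(=O)Cc1ccc(Cc2ccc(OCc3ccccc3)c(OC)c2)c(C)c1-c1ccc(OCc2ccccc2)c(OC)c1
F2 | step 10 | {4-[4-(benzyloxy)-3-methoxybenzyl]-2-[4-(benzyloxy)-3-methoxyphenyl]-3-methylphenyl}acetyl chloride | ClC(=O)Cc1ccc(Cc2ccc(OCc3ccccc3)c(OC)c2)c(C)c1-c1ccc(OCc2ccccc2)c(OC)c1
F3 | step 11 | 7-[4-(benzyloxy)-3-methoxybenzyl]-5-[4-(benzyloxy)-3-methoxyphenyl]-3,4,4-trimethoxy-6-methylnaphthalen-1(4H)-one (quinone monoketal) | COC1=CC(=O)c2cc(Cc3ccc(OCc4ccccc4)c(OC)c3)c(C)c(-c3ccc(OCc4ccccc4)c(OC)c3)c2C1(OC)OC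
F4 | step 8 | 1-{4-[4-(benzyloxy)-3-methoxybenzyl]-2-[4-(benzyloxy)-3-methoxyphenyl]-3-methylphenyl}ethan-1-one | CC(=O)c1ccc(Cc2ccc(OCc3ccccc3)c(OC)c2)c(C)c1-c1ccc(OCc2ccccc2)c(OC)c1
F5 | step 8 | 1-{4-[4-(benzyloxy)-3-methoxybenzyl]-2-[4-(benzyloxy)-3-methoxyphenyl]-3-methylphenyl}-4,4,4-trifluorobutane-1,3-dione | O=C(CC(=O)C(F)(F)F)c1ccc(Cc2ccc(OCc3ccccc3)c(OC)c2)c(C)c1-c1ccc(OCc2ccccc2)c(OC)c1
F6 | step 7 | methyl 4-[4-(benzyloxy)-3-methoxybenzyl]-2-bromo-3-methylbenzoate | COC(=O)c1ccc(Cc2ccc(OCc3ccccc3)c(OC)c2)c(C)c1Br
F7 | step 7 | methyl 4-[4-(benzyloxy)-3-methoxybenzyl]-2-[4-(benzyloxy)-3-methoxyphenyl]-3-methylbenzoate | COC(=O)c1ccc(Cc2ccc(OCc3ccccc3)c(OC)c2)c(C)c1-c1ccc(OCc2ccccc2)c(OC)c1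
F0 | step 12 | none | none
A1 | alternative 1 | 3-[3-methoxy-4-(methoxymethoxy)phenyl]prop-2-yn-1-yl (2E)-3-(2,4,5-trimethoxyphenyl)prop-2-enoate | COCOc1ccc(C#CCOC(=O)/C=C/c2cc(OC)c(OC)cc2OC)cc1OC
A2 | alternative 1 | 8-[3-methoxy-4-(methoxymethoxy)phenyl]-1,2,4-trimethoxynaphthalene fused at C6/C7 to a γ-lactone (carbonyl on C6, CH2O on C7; target numbering) | COc1cc(OC)c2cc3C(=O)OCc3c(-c3ccc(OCOC)c(OC)c3)c2c1OC
A3 | alternative 2 | (1E)-1-[4-(tert-butyldimethylsilyloxy)-3-methoxyphenyl]-3-[4-(tert-butyldimethylsilyloxy)-3-methoxybenzyl]-2-methylbuta-1,3-diene | C=C(Cc1ccc(O[Si](C)(C)C(C)(C)C)c(OC)c1)/C(C)=C/c1ccc(O[Si](C)(C)C(C)(C)C)c(OC)c1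
A4 | alternative 2 | 2-bromo-6-methoxy-1,4-benzoquinone | COC1=CC(=O)C=C(Br)C1=O
A5 | alternative 2 | 6-[4-(tert-butyldimethylsilyloxy)-3-methoxybenzyl]-8-[4-(tert-butyldimethylsilyloxy)-3-methoxyphenyl]-2-methoxy-7-methyl-5,8-dihydronaphthalene-1,4-dione (racemic at C8) | COC1=CC(=O)C2=C(C1=O)C(c1ccc(O[Si](C)(C)C(C)(C)C)c(OC)c1)C(C)=C(Cc1ccc(O[Si](C)(C)C(C)(C)C)c(OC)c1)C2
A6 | alternative 3 | 4,5,7-trimethoxy-3-[3-methoxy-4-(methoxymethoxy)phenyl]-2-[3-methoxy-4-(methoxymethoxy)benzyl]-1H-indene | COc1cc(OC)c2c(c1OC)C(c1ccc(OCOC)c(OC)c1)=C(Cc1ccc(OCOC)c(OC)c1)C2
A7 | alternative 3 | 7-bromo-1,2,4-trimethoxy-8-[3-methoxy-4-(methoxymethoxy)phenyl]-6-[3-methoxy-4-(methoxymethoxy)benzyl]naphthalene | COc1cc(OC)c2cc(Cc3ccc(OCOC)c(OC)c3)c(Br)c(-c3ccc(OCOC)c(OC)c3)c2c1OC
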